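All runs are calculated from invented constants.

I began with the constants the earlier runs could give, for these flasks and readings:

| setting | summer | noon | blue | red | grey |
|---|---|---|---|---|---|
| substrate | 11 mM | 11 mM | 11 mM | 11 mM | 11 mM |
| first nucleophile | 8.1 mM | 18 mM | 12.1 mM | 12.1 mM | 12.1 mM |
| second nucleophile | 11.5 mM | 11.5 mM | 11.5 mM | 11.5 mM | 11.5 mM |
| protic impurity | 3.3 mM | 3.3 mM | 3.30 mM | 3.30 mM | 3.30 mM |
| temperature | −25 °C | 0 °C | 20 °C | −20 °C | 0 °C |
| remark | run made earlier | run made earlier |  |  |  |
| time |  |  | 12 min | 12 min | 12 min |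

| run | time / min | target / % | substrate / % |
|---|---|---|---|
| summer | 12.0 | 0 | 99 |
| summer | 40.0 | 1 | 98 |
| summer | 60.0 | 0 | 96 |
| summer | 90.0 | 3 | 95 |
| summer | 150 | 0 | 88 |
| noon | 8.00 | 8 | 74 |
| noon | 15.0 | 10 | 57 |
| noon | 20.0 | 12 | 46 |
| noon | 30.0 | 16 | 29 |
| noon | 40.0 | 20 | 19 |

(readings scatter by 1.5 percentage points)

- the flask with the highest amount of target, in percent of the substrate charged ("all alike" if they lie within 1.5 percentage points) (blue / red / grey / all alike)
- final target, as a percentage of the substrate charged, in blue
- final target, as a percentage of the substrate charged, in red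
- final target, as a percentage of the substrate charged, in grey

In noon the substrate fell from 74% to 19% without bending on a log scale, so I took a first-order constant k, 0.0425 min⁻¹ at 0 °C. Summer reads 8.54 × 10⁻⁴ min⁻¹ at −25 °C. Assuming the first nucleophile's charge does not enter, the two give an activation energy of 88.1 kJ mol⁻¹, a reading with their scatter.

For grey, k times 12 min gives 0.510. That number, the substrate lifetimes a flask gets in its time, is N, and I took the substrate left to be e^(−N). Blue gets 7.19 and red 0.0238.

Then I turned the question round: what would have to be true for blue not to lead? Noon's last reading puts target at a share s of 0.247 of the substrate lost. By N, blue loses 99.9% and grey 39.9%, so grey could match blue with a share 2.50 times blue's. Noon's readings put the share at 0.308 first and 0.247 last. With s held, I reckoned 24.7% in blue, 9.86% in grey and 0.581% in red, a gap of 15 percentage points between blue and grey against a margin of 1.5 points.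

The forecast said blue, with 26% in blue, 0.5% in red and 9% in grey, noting that “Target appears without a lag and stays at about 0.24 of the substrate lost”. My blue lies below its number and my grey above.

The richest flask was blue, with 25.9% of target, against 0.474% in red and 7.07% in grey.

    first nucleophile + protic impurity → quenched reagent (k = 5.50 M⁻¹ min⁻¹, Ea = 55.0 kJ mol⁻¹)
    second nucleophile + intermediate → other capture product (k = 31000 M⁻¹ min⁻¹, Ea = 38.0 kJ mol⁻¹)
    first nucleophile ⇌ dormant form (K = 1.60, k = 1.20 min⁻¹, Ea = 65.0 kJ mol⁻¹, ΔH = −6.00 kJ mol⁻¹)
    substrate ⇌ intermediate (K = 0.120, k = 0.0400 min⁻¹, Ea = 87.0 kJ mol⁻¹, ΔH = −7.00 kJ mol⁻¹)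
    intermediate → side product (k = 0.170 min⁻¹, Ea = 70.0 kJ mol⁻¹)
    first nucleophile + intermediate → target (k = 15000 M⁻¹ min⁻¹, Ea = 42.0 kJ mol⁻¹)
    (constants at 0 °C)

Blue kept 0.15% of its substrate, the limiting reagent there, and grey 62%, where N gave 0.0754% and 60.0%. At the asked time in blue, second nucleophile was taking the intermediate 2.1 times as fast as first nucleophile, and blue held 73.8% of other capture product against 25.9% of target. The neighbour with 48 mM of first nucleophile keeps blue's temperature and time, so N as I reckoned it stays 7.19, which again gives 0.0754% of substrate but not the split. That flask kept 0.146% of substrate and made 54.1% of target.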